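**Plan**

1. Cuts, last-made first: the C7 ester and 3-O-silyl groups; the C12 carbinol (from a 12-ketone) and C16=C17 (from a 16-ketone); C12–C13, which opens ring C; C3–C4 (ring A); C4–C5 and C10–C1 (lactone and its carbinol carbon); C5–C6 (ring B); C8–C9.
2. Enabling feature: the C12(OH)–C13(OH) pair next to C16 is a reductive-aldol (pinacol-type) retron. With C12–C13 cut and C16 a ketone, ring D (C8, C14, C13, C16, C15) is a spiro cyclopentane-1,2-dione with two identical arms, so C8 is not yet a stereocentre and closing ring C desymmetrises it.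
3. Forward order: symmetric ring D (masked cis-diol) → C8–C9 bond → ring B (hydroacylation) → 19,10-lactone (tethered Michael) → ring A (aldol) → ring C last (SmI2 reductive aldol of the dione onto the C12 aldehyde).
4. Stereochemistry: C9 comes from an iridium-catalysed asymmetric allylic alkylation, the only reagent-controlled centre. C10, C5, C4, C6 and C3 are relayed from C9 (anti addition, tether, thermodynamic ester, aldol). C8 and C13 come from the arm-selective closure of ring C. C12 comes from hydride attack on the 12-ketone on the face away from C10.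

Key step: step 20

Remark: atoms are cited with gibberellane numbering (ring A: C1–C5, C10; ring B: C5, C6, C8, C9, C10; ring C: C8, C9, C11–C14; ring D: C8, C13–C16; β is the face of H5 and H9); where a stereocentre is erased later (the ester-bearing carbon of 2 and 3, the spiro carbon C8 of 10–26, C4 of 21–23, C12 of 29 and 30) the expected major isomer is drawn.

**Route**

Step 1
Reactants: 1 methyl cyclopent-3-ene-1-carboxylate
Product: 2 methyl cis-3,4-dihydroxycyclopentane-1-carboxylate (hydroxyls trans to the ester)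
Conditions: K2OsO2(OH)4 (1 mol %), NMO, acetone/H2O, 0 °C → rt
Reagents that add atoms: N-methylmorpholine N-oxide C[N+]1([O-])CCOCC1; water O
Why: catalytic OsO4 cis-dihydroxylation of the only alkene should give the meso cis-diol, mainly anti to the ester; the ester-bearing carbon (C8) becomes planar again in step 3, so both diastereomers converge.

Step 2
Reactants: 2 methyl cis-3,4-dihydroxycyclopentane-1-carboxylate
Product: 3 methyl cis-3,4-(isopropylidenedioxy)cyclopentane-1-carboxylate
Conditions: Me2C(OMe)2, p-TsOH (cat.), acetone, rt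
Reagents that add atoms: 2,2-dimethoxypropane COC(C)(C)OC
Why: acid-catalysed acetonide formation (transketalisation) on a cis-1,2-diol keeps ring D locally symmetric and inert to the oxidations and organometallics that follow.

Step 3
Reactants: 3 methyl cis-3,4-(isopropylidenedioxy)cyclopentane-1-carboxylate
Product: 5 O-methyl O-trimethylsilyl ketene acetal of ester 3, via lithium ester enolate 4 (not isolated)
Conditions: LiN(i-Pr)2, THF, −78 °C; TMSCl, −78 °C → rt; filtration and concentration under argon
Reagents that add atoms: chlorotrimethylsilane C[Si](C)(C)Cl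
Why: kinetic ester enolisation and O-silylation (the protocol used for Ireland–Claisen substrates) should give the fully substituted ketene acetal, which has no E/Z problem because the two ring arms are equivalent.

Step 4
Reactants: 6 3-[(tert-butyldimethylsilyl)oxy]propanal
Product: 7 ethyl (E)-5-[(tert-butyldimethylsilyl)oxy]pent-2-enoate
Conditions: (EtO)2P(O)CH2CO2Et, NaH, THF, 0 °C → rt
Reagents that add atoms: triethyl phosphonoacetate CCOC(=O)CP(=O)(OCC)OCC
Why: Horner–Wadsworth–Emmons olefination with a stabilised phosphonate should give the E-enoate.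

Step 5
Reactants: 7 ethyl (E)-5-[(tert-butyldimethylsilyl)oxy]pent-2-enoate
Product: 8 (E)-5-[(tert-butyldimethylsilyl)oxy]pent-2-en-1-ol
Conditions: i-Bu2AlH (2.2 equiv), CH2Cl2, −78 °C; aq potassium sodium tartrate work-up
Reagents that add atoms: none
Why: 1,2-reduction of an enoate with i-Bu2AlH gives the allylic alcohol without touching the alkene geometry or the silyl ether.

Step 6
Reactants: 8 (E)-5-[(tert-butyldimethylsilyl)oxy]pent-2-en-1-ol
Product: 9 (E)-5-[(tert-butyldimethylsilyl)oxy]pent-2-en-1-yl methyl carbonate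
Conditions: ClCO2Me, pyridine, CH2Cl2, 0 °C
Reagents that add atoms: methyl chloroformate COC(=O)Cl
Why: O-acylation gives the allylic carbonate, the ionisable leaving group for the allylic substitution (it releases methoxide and CO2).

Step 7
Reactants: 5 O-methyl O-trimethylsilyl ketene acetal of ester 3; 9 (E)-5-[(tert-butyldimethylsilyl)oxy]pent-2-en-1-yl methyl carbonate
Product: 10 methyl 1-[(3S)-5-(tert-butyldimethylsilyloxy)pent-1-en-3-yl]-cis-3,4-(isopropylidenedioxy)cyclopentane-1-carboxylate (branch trans to the dioxolane)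
Conditions: [Ir(cod)Cl]2 (2 mol %), O,O′-(1,1′-binaphthalene-2,2′-diyl) N,N-bis(1-phenylethyl)phosphoramidite (4 mol %, the enantiomer that gives (3S); pre-formed cyclometalated complex), THF, 25–40 °C
Reagents that add atoms: none
Why: iridium-catalysed branch-selective asymmetric allylic alkylation (Tsuji–Trost type) of a silyl ketene acetal, activated by the methoxide that the carbonate releases, should set C9 at the substituted allyl terminus under catalyst control while C8 becomes quaternary; the allyl unit should enter anti to the dioxolane, and either arrangement at C8 converges at 27.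

Step 8
Reactants: 10 methyl ester with the C8–C9 bond
Product: 11 1-[(3S)-5-(tert-butyldimethylsilyloxy)pent-1-en-3-yl]-cis-3,4-(isopropylidenedioxy)cyclopentane-1-carbaldehyde
Conditions: i-Bu2AlH (1.1 equiv), toluene, −78 °C; aq potassium sodium tartrate work-up
Reagents that add atoms: none
Why: partial reduction of a neopentyl ester with i-Bu2AlH should stop at the aluminium hemiacetal, which releases the non-enolisable aldehyde on work-up.

Step 9
Reactants: 11 quaternary carbaldehyde bearing the C9 vinyl group
Product: 12 spiro ketone of rings B and D (C6 ketone; C5 and C10 methylenes; C9 bearing CH2CH2OTBS; C8 spiro to the acetonide ring)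
Conditions: [Rh(nbd)(dppe)]ClO4 (5 mol %, activated with H2), CH2Cl2, rt
Reagents that add atoms: none
Why: intramolecular hydroacylation of a 4-pentenal with cationic monovalent rhodium (C–H oxidative addition, alkene insertion, reductive elimination) closes ring B as a cyclopentanone; the α-quaternary carbon disfavours decarbonylation and C9 is not touched.

Step 10
Reactants: 12 spiro ketone of rings B and D
Product: 14 C6 enol triflate (C5=C6), via potassium enolate 13 (not isolated)
Conditions: KN(SiMe3)2, THF, −78 °C; PhNTf2, −78 → 0 °C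
Reagents that add atoms: N-phenylbis(trifluoromethanesulfonimide) O=S(=O)(N(c1ccccc1)S(=O)(=O)C(F)(F)F)C(F)(F)F
Why: the ketone can enolise only toward C5 because C8 is quaternary, so enolate O-sulfonylation is regiospecific.

Step 11
Reactants: 14 C6 enol triflate
Product: 15 2-(trimethylsilyl)ethyl cyclopentenecarboxylate (C7 ester on C6; C5=C6)
Conditions: Pd(OAc)2 (5 mol %), dppf, CO (1 atm), Me3SiCH2CH2OH, Et3N, DMF, 50 °C
Reagents that add atoms: carbon monoxide [C-]#[O+]; 2-(trimethylsilyl)ethanol C[Si](C)(C)CCO
Why: palladium-catalysed alkoxycarbonylation of an enol triflate (oxidative addition to zerovalent palladium, CO insertion, alcoholysis) installs C7 as an ester that fluoride removes at the end.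

Step 12
Reactants: 15 2-(trimethylsilyl)ethyl cyclopentenecarboxylate
Product: 16 enone (C10 ketone conjugated with C5=C6–CO2R; C9 bearing CH2CH2OTBS)
Conditions: Rh2(cap)4 (dirhodium tetracaprolactamate, 1 mol %), t-BuOOH, K2CO3, CH2Cl2, rt
Reagents that add atoms: tert-butyl hydroperoxide CC(C)(C)OO
Why: allylic C–H oxidation by tert-butylperoxyl radicals should attack the only allylic methylene (C10; the other allylic position, C8, is quaternary and ring D is saturated) and give the γ-keto enoate, the mild heterogeneous base leaving C9 unepimerised.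

Step 13
Reactants: 16 enone; 17 3,3-diethoxyprop-1-yne
Product: 20 C10 tertiary propargylic propionate (C10–O α; alkynyl β), via lithium acetylide 18 (not isolated), via lithium alkoxide 19 (not isolated)
Conditions: 17, n-BuLi, THF, −78 °C; add 16, −78 °C; then (EtCO)2O, DMAP (cat.), −78 → 0 °C
Reagents that add atoms: propionic anhydride CCC(=O)OC(=O)CC
Why: 1,2-addition of a lithium acetylide to the enone carbonyl on the face anti to the adjacent C9 side chain sets C10, and in situ acylation of the alkoxide supplies the C4/C18/C19 propionate.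

Step 14
Reactants: 20 C10 tertiary propargylic propionate
Product: 21 alkynyl 19,10-γ-lactone (C4–C5 bond made; H5 β; C6 ester β)
Conditions: KN(SiMe3)2 (0.2 equiv), THF, −78 → −20 °C; AcOH quench
Reagents that add atoms: none
Why: intramolecular Michael addition (5-exo-trig) of the propionate enolate to the C5=C6 enoate forms the lactone; the C10–O tether forces cis fusion at C5 and the C6 ester enolate should protonate/equilibrate trans to C4.

Step 15
Reactants: 21 alkynyl 19,10-γ-lactone
Product: 22 (Z)-alkenyl lactone (C1=C2 cis; C3 as diethyl acetal)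
Conditions: H2 (1 atm), Pd/CaCO3 poisoned with Pb(OAc)2, quinoline, EtOAc, rt
Reagents that add atoms: none
Why: Lindlar semi-hydrogenation gives the cis-alkene that ring A requires; no other reducible alkene is present.

Step 16
Reactants: 22 (Z)-alkenyl lactone
Product: 23 (Z)-enal lactone (C3 aldehyde)
Conditions: PPTS (cat.), acetone/H2O, 0 °C → rt; used at once
Reagents that add atoms: water O
Why: an allylic diethyl acetal hydrolyses far faster than the acetonide (which acetone as solvent preserves) or the primary silyl ether, releasing the Z-enal under conditions too mild for Z/E isomerisation.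

Step 17
Reactants: 23 (Z)-enal lactone
Product: 25 ring A-closed 3β-triisopropylsilyloxy-Δ1-19,10-lactone (ring D acetonide; C12 OTBS), via potassium aldolate 24 (not isolated)
Conditions: KN(SiMe3)2 (1.1 equiv), 18-crown-6, THF, −78 °C; TIPSOTf, −78 → −40 °C
Reagents that add atoms: triisopropylsilyl trifluoromethanesulfonate CC(C)[Si](OS(=O)(=O)C(F)(F)F)(C(C)C)C(C)C
Why: intramolecular aldol of the lactone enolate (the lactone α-proton is more acidic and less hindered than H6) onto the Z-enal closes ring A; C4 is fixed by the bridged geometry, C3 should come from an open, dipole-minimised transition state (non-chelating potassium/crown ether, oxygen anti to C19), and silylation of the aldolate blocks retro-aldol.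

Step 18
Reactants: 25 ring A-closed 3β-triisopropylsilyloxy lactone
Product: 26 triol (C12 primary alcohol and ring D cis-diol)
Conditions: CSA (cat.), MeOH, 0 °C → rt
Reagents that add atoms: none
Why: acid-catalysed methanolysis removes the acetonide and the primary TBS ether, while the hindered secondary TIPS ether, lactone and ester should survive.

Step 19
Reactants: 26 triol
Product: 27 C12 aldehyde with spiro ring D as the cyclopentane-1,2-dione
Conditions: IBX (excess), DMSO, rt; used crude
Reagents that add atoms: none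
Why: hypervalent-iodine (IBX) oxidation takes the primary alcohol to the aldehyde and the cis-diol to the 1,2-dione without glycol cleavage; in 27 ring D is symmetric and C8 is no stereocentre.

Step 20
Reactants: 27 C12 aldehyde with spiro ring D as the cyclopentane-1,2-dione
Product: 29 tetracyclic 12,13-diol 16-ketone (17-nor-16-oxo; 12-hydroxyl syn to C16), via samarium enediolate 28 (not isolated)
Conditions: SmI2 (2.2 equiv, 0.1 M in THF), THF, −78 °C; aq NH4Cl
Reagents that add atoms: none
Why: Proposed new method: two equivalents of SmI2 should reduce the cyclopentane-1,2-dione (or its enol tautomer) much faster than the aliphatic aldehyde to the trivalent-samarium enediolate 28, whose carbon C13 then adds to the tethered C12 aldehyde in an aldol step, a net intramolecular pinacol-type cross-coupling that would form the same C12–C13 bond if the aldehyde ketyl arose first and added to the dione carbonyl. The closest known reaction types are the SmI2 keto-aldehyde pinacol cyclisation, low-valent-metal cross-coupling of 1,2-dicarbonyl compounds with aldehydes, and aldol reactions of samarium enolates made by reducing α-heterosubstituted ketones. Ring C closes in a 6-(enolexo)-exo-trig mode onto the aldehyde, giving the bridged bicyclo[3.2.1]octane with ring D already present. C8 and C13 are set together by which of the two equivalent enediolate carbons reacts: the C9 stereocentre holds the CH2CHO arm on the α face of ring B, the face that also carries one arm of the spiro ring, so bonding to the nearer carbon (which thereby becomes C13) gives the cis-fused junction of rings B and C found in the target, whereas bonding to the far carbon would need a strained trans-fused transition state. C12 should arise from a chair chelate in which samarium bridges O16 and the aldehyde oxygen (hydroxyl syn to C16); this centre is corrected in steps 22 and 23. The step needs chemoselectivity (dione before aldehyde, allylic lactone and esters untouched at −78 °C) and arm selectivity, which the reduction potentials and the tether geometry should secure.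

Step 21
Reactants: 29 tetracyclic 12,13-diol 16-ketone
Product: 30 16-methylene 12,13-diol (12-epi)
Conditions: Zn, CH2Br2, TiCl4 (reagent aged at 5 °C), THF/CH2Cl2, 0 °C → rt
Reagents that add atoms: dibromomethane BrCBr
Why: Lombardo methylenation with the non-basic zinc/titanium carbenoid converts the hindered 16-ketone into the exocyclic alkene without α-ketol rearrangement and leaves ester, lactone and free hydroxyls alone.

Step 22
Reactants: 30 16-methylene 12,13-diol
Product: 31 13-hydroxy-12-ketone
Conditions: Dess–Martin periodinane, NaHCO3, CH2Cl2, 0 °C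
Reagents that add atoms: none
Why: Dess–Martin oxidation of the only free secondary alcohol gives the 12-ketone; the tertiary 13-hydroxyl cannot be oxidised.

Step 23
Reactants: 31 13-hydroxy-12-ketone
Product: 32 2-(trimethylsilyl)ethyl ester 3-O-triisopropylsilyl ether of the target (12-hydroxygibberellic acid)
Conditions: LiBH(s-Bu)3 (2.5 equiv), THF, −78 °C; aq NH4Cl
Reagents that add atoms: none
Why: the bulky hydride should attack the 12-ketone equatorially from the C16 side because the axial face is blocked by the syn-axial C10 (as in hindered cyclohexanones with a syn-axial substituent), giving the axial 12-hydroxyl of the target, anti to C16; no conjugated enone is present.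

Step 24
Reactants: 32 2-(trimethylsilyl)ethyl ester 3-O-triisopropylsilyl ether of the target
Product: 33 target gibberellin, number 87 of the gibberellin A series (12-hydroxygibberellic acid)
Conditions: n-Bu4NF, THF, 0 °C → rt; dilute aq HCl to pH 3
Reagents that add atoms: none
Why: fluoride cleaves the silyl ether and fragments the 2-(trimethylsilyl)ethyl ester (β-elimination to ethene) in one operation, under conditions milder than the hydroxide that would rearrange the allylic lactone.

**Compound list**

1 | methyl cyclopent-3-ene-1-carboxylate | COC(=O)C1CC=CC1 | starting material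
2 | methyl cis-3,4-dihydroxycyclopentane-1-carboxylate (hydroxyls trans to ester) | COC(=O)[C@H]1C[C@H](O)[C@H](O)C1 | intermediate
3 | methyl cis-3,4-(isopropylidenedioxy)cyclopentane-1-carboxylate | COC(=O)[C@H]1C[C@@H]2OC(C)(C)O[C@@H]2C1 | intermediate
4 | lithium ester enolate of 3 | COC([O-])=C1C[C@@H]2OC(C)(C)O[C@@H]2C1.[Li+] | intermediate (not isolated)
5 | O-methyl O-trimethylsilyl ketene acetal of 3 | COC(O[Si](C)(C)C)=C1C[C@@H]2OC(C)(C)O[C@@H]2C1 | intermediate
6 | 3-[(tert-butyldimethylsilyl)oxy]propanal | CC(C)(C)[Si](C)(C)OCCC=O | starting material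
7 | ethyl (E)-5-[(tert-butyldimethylsilyl)oxy]pent-2-enoate | CCOC(=O)/C=C/CCO[Si](C)(C)C(C)(C)C | intermediate
8 | (E)-5-[(tert-butyldimethylsilyl)oxy]pent-2-en-1-ol | OC/C=C/CCO[Si](C)(C)C(C)(C)C | intermediate
9 | (E)-5-[(tert-butyldimethylsilyl)oxy]pent-2-en-1-yl methyl carbonate | COC(=O)OC/C=C/CCO[Si](C)(C)C(C)(C)C | intermediate
10 | methyl 1-[(3S)-5-(tert-butyldimethylsilyloxy)pent-1-en-3-yl]-cis-3,4-(isopropylidenedioxy)cyclopentane-1-carboxylate | C=C[C@H](CCO[Si](C)(C)C(C)(C)C)[C@@]1(C(=O)OC)C[C@@H]2OC(C)(C)O[C@@H]2C1 | intermediate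
11 | corresponding cyclopentane-1-carbaldehyde | C=C[C@H](CCO[Si](C)(C)C(C)(C)C)[C@@]1(C=O)C[C@@H]2OC(C)(C)O[C@@H]2C1 | intermediate
12 | spiro ketone of rings B and D (C6 ketone) | O=C1CC[C@H](CCO[Si](C)(C)C(C)(C)C)[C@]12C[C@@H]3OC(C)(C)O[C@@H]3C2 | intermediate
13 | potassium enolate of 12 | [K+].[O-]C1=CC[C@H](CCO[Si](C)(C)C(C)(C)C)[C@]12C[C@@H]3OC(C)(C)O[C@@H]3C2 | intermediate (not isolated)
14 | C6 enol triflate | FC(F)(F)S(=O)(=O)OC1=CC[C@H](CCO[Si](C)(C)C(C)(C)C)[C@]12C[C@@H]3OC(C)(C)O[C@@H]3C2 | intermediate
15 | 2-(trimethylsilyl)ethyl cyclopentenecarboxylate (C7 on C6) | C[Si](C)(C)CCOC(=O)C1=CC[C@H](CCO[Si](C)(C)C(C)(C)C)[C@]12C[C@@H]3OC(C)(C)O[C@@H]3C2 | intermediate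
16 | enone (C10 ketone, C5=C6 ester) | C[Si](C)(C)CCOC(=O)C1=CC(=O)[C@H](CCO[Si](C)(C)C(C)(C)C)[C@]12C[C@@H]3OC(C)(C)O[C@@H]3C2 | intermediate
17 | 3,3-diethoxyprop-1-yne | C#CC(OCC)OCC | starting material
18 | lithium 3,3-diethoxyprop-1-yn-1-ide | [Li+].[C-]#CC(OCC)OCC | intermediate (not isolated)
19 | lithium C10 alkoxide | [Li+].[O-][C@@]1(C#CC(OCC)OCC)C=C(C(=O)OCC[Si](C)(C)C)[C@@]2(C[C@@H]3OC(C)(C)O[C@@H]3C2)[C@H]1CCO[Si](C)(C)C(C)(C)C | intermediate (not isolated)
20 | C10 tertiary propargylic propionate | CCC(=O)O[C@@]1(C#CC(OCC)OCC)C=C(C(=O)OCC[Si](C)(C)C)[C@@]2(C[C@@H]3OC(C)(C)O[C@@H]3C2)[C@H]1CCO[Si](C)(C)C(C)(C)C | intermediate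
21 | alkynyl 19,10-γ-lactone | CC(C)(C)[Si](C)(C)OCC[C@H]1[C@@]2(C#CC(OCC)OCC)OC(=O)[C@H](C)[C@H]2[C@H](C(=O)OCC[Si](C)(C)C)[C@@]13C[C@@H]4OC(C)(C)O[C@@H]4C3 | intermediate
22 | (Z)-alkenyl lactone, diethyl acetal | CC(C)(C)[Si](C)(C)OCC[C@H]1[C@@]2(/C=C\C(OCC)OCC)OC(=O)[C@H](C)[C@H]2[C@H](C(=O)OCC[Si](C)(C)C)[C@@]13C[C@@H]4OC(C)(C)O[C@@H]4C3 | intermediate
23 | (Z)-enal lactone | CC(C)(C)[Si](C)(C)OCC[C@H]1[C@@]2(/C=C\C=O)OC(=O)[C@H](C)[C@H]2[C@H](C(=O)OCC[Si](C)(C)C)[C@@]13C[C@@H]4OC(C)(C)O[C@@H]4C3 | intermediate
24 | potassium C3 aldolate | CC(C)(C)[Si](C)(C)OCC[C@H]1[C@@]23C=C[C@H]([O-])[C@@](C)(C(=O)O2)[C@H]3[C@H](C(=O)OCC[Si](C)(C)C)[C@@]14C[C@@H]5OC(C)(C)O[C@@H]5C4.[K+] | intermediate (not isolated)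
25 | ring A-closed 3β-triisopropylsilyloxy-Δ1-19,10-lactone | CC(C)(C)[Si](C)(C)OCC[C@H]1[C@@]23C=C[C@H](O[Si](C(C)C)(C(C)C)C(C)C)[C@@](C)(C(=O)O2)[C@H]3[C@H](C(=O)OCC[Si](C)(C)C)[C@@]14C[C@@H]5OC(C)(C)O[C@@H]5C4 | intermediate
26 | triol (C12 alcohol, ring D cis-diol) | OCC[C@H]1[C@@]23C=C[C@H](O[Si](C(C)C)(C(C)C)C(C)C)[C@@](C)(C(=O)O2)[C@H]3[C@H](C(=O)OCC[Si](C)(C)C)[C@@]14C[C@H](O)[C@H](O)C4 | intermediate
27 | C12 aldehyde with ring D 1,2-dione | O=CC[C@H]1[C@@]23C=C[C@H](O[Si](C(C)C)(C(C)C)C(C)C)[C@@](C)(C(=O)O2)[C@H]3[C@H](C(=O)OCC[Si](C)(C)C)C14CC(=O)C(=O)C4 | intermediate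
28 | samarium enediolate of 27 | O=CC[C@H]1[C@@]23C=C[C@H](O[Si](C(C)C)(C(C)C)C(C)C)[C@@](C)(C(=O)O2)[C@H]3[C@H](C(=O)OCC[Si](C)(C)C)C14CC([O-])=C([O-])C4.[Sm+3].[Sm+3].[I-].[I-].[I-].[I-] | intermediate (not isolated)
29 | tetracyclic 12,13-diol 16-ketone (12-epi) | O=C1C[C@]23C[C@@]1(O)[C@H](O)C[C@H]2[C@@]12C=C[C@H](O[Si](C(C)C)(C(C)C)C(C)C)[C@@](C)(C(=O)O1)[C@H]2[C@@H]3C(=O)OCC[Si](C)(C)C | intermediate
30 | 16-methylene 12,13-diol (12-epi) | C=C1C[C@]23C[C@@]1(O)[C@H](O)C[C@H]2[C@@]12C=C[C@H](O[Si](C(C)C)(C(C)C)C(C)C)[C@@](C)(C(=O)O1)[C@H]2[C@@H]3C(=O)OCC[Si](C)(C)C | intermediate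
31 | 13-hydroxy-12-ketone | C=C1C[C@]23C[C@@]1(O)C(=O)C[C@H]2[C@@]12C=C[C@H](O[Si](C(C)C)(C(C)C)C(C)C)[C@@](C)(C(=O)O1)[C@H]2[C@@H]3C(=O)OCC[Si](C)(C)C | intermediate
32 | 2-(trimethylsilyl)ethyl ester 3-O-triisopropylsilyl ether of the target (12-hydroxygibberellic acid) | C=C1C[C@]23C[C@@]1(O)[C@@H](O)C[C@H]2[C@@]12C=C[C@H](O[Si](C(C)C)(C(C)C)C(C)C)[C@@](C)(C(=O)O1)[C@H]2[C@@H]3C(=O)OCC[Si](C)(C)C | intermediate
33 | target gibberellin, number 87 of the gibberellin A series (12-hydroxygibberellic acid; 12-hydroxyl axial on ring C and anti to C16) | C=C1C[C@]23C[C@@]1(O)[C@@H](O)C[C@H]2[C@@]12C=C[C@H](O)[C@@](C)(C(=O)O1)[C@H]2[C@@H]3C(=O)O | target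

**Totals**

Total step count: 24. Longest linear sequence: 21 steps (steps 1–3 and 7–24); steps 4–6 prepare the allylic carbonate.

**Steps most likely to fail**

Step 20 (proposed new method). The electron transfer may not stop at the enediolate (further reduction of the ketol, or reduction or pinacol dimerisation at the aldehyde), or closure may go through the distal enediolate carbon. The fallback sets out from triol 26 and uses known reactions only. Chemoselective oxidation of the vicinal diol with catalytic [(neocuproine)Pd(OAc)]2(OTf)2 and benzoquinone in MeCN/H2O, which should leave the isolated primary alcohol alone, gives the ring D α-ketol F1; its regioisomer leads to the same enediol. Oxidation of the primary alcohol with catalytic TEMPO and PhI(OAc)2 should give the keto-aldehyde F2. A base-mediated direct aldol of the α-hydroxy ketone through its enediolate (DBU in THF, or catalytic Et2Zn with an amino-alcohol ligand), run under equilibrating conditions that favour the cis-fused bicyclo[3.2.1]octane, returns to the route at 29.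

Step 17. Facial selectivity at the aldehyde may be poor and give mainly the 3α-epimer, or the Z-enal may isomerise before it cyclises. The fallback sets out from 23. The aldol is run with LiN(SiMe3)2 and quenched with acetic acid to give the 3α-alcohol F3. Mitsunobu inversion (4-nitrobenzoic acid, PPh3, diisopropyl azodicarboxylate) gives the 3β-(4-nitrobenzoate) F4. Methanolysis (K2CO3, MeOH, 0 °C) gives the 3β-alcohol F5, and silylation (TIPSOTf, 2,6-lutidine) returns to the route at 25.

Step 7. The hindered, fully substituted ketene acetal may give poor branched-to-linear selectivity or low enantioselectivity. The fallback sets out from 3. Saponification (LiOH, THF/H2O) gives cis-3,4-(isopropylidenedioxy)cyclopentane-1-carboxylic acid F6. Esterification with allylic alcohol 8 (DCC, DMAP) gives the allyl ester F7. Ireland–Claisen rearrangement (LiN(i-Pr)2, TMSCl, THF, −78 °C → reflux; aqueous work-up) forms the C8–C9 bond without enantiocontrol and should give the (3S)-acid F8 together with its mirror image, the (3R)-acid F9. Preparative chromatography on a chiral stationary phase separates the two, and methylation of F8 with Me3SiCHN2 returns to the route at 10.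

**Further compounds**

F1 | step 20 | ring D α-ketol of triol 26 (one carbinol carbon oxidised) | OCC[C@H]1[C@@]23C=C[C@H](O[Si](C(C)C)(C(C)C)C(C)C)[C@@](C)(C(=O)O2)[C@H]3[C@H](C(=O)OCC[Si](C)(C)C)[C@@]14CC(=O)[C@H](O)C4
F2 | step 20 | C12 aldehyde of α-ketol F1 | O=CC[C@H]1[C@@]23C=C[C@H](O[Si](C(C)C)(C(C)C)C(C)C)[C@@](C)(C(=O)O2)[C@H]3[C@H](C(=O)OCC[Si](C)(C)C)[C@@]14CC(=O)[C@H](O)C4
F3 | step 17 | ring A-closed 3α-alcohol (3-epimer) | CC(C)(C)[Si](C)(C)OCC[C@H]1[C@@]23C=C[C@@H](O)[C@@](C)(C(=O)O2)[C@H]3[C@H](C(=O)OCC[Si](C)(C)C)[C@@]14C[C@@H]5OC(C)(C)O[C@@H]5C4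
F4 | step 17 | 3β-(4-nitrobenzoate) | CC(C)(C)[Si](C)(C)OCC[C@H]1[C@@]23C=C[C@H](OC(=O)c6ccc(cc6)[N+](=O)[O-])[C@@](C)(C(=O)O2)[C@H]3[C@H](C(=O)OCC[Si](C)(C)C)[C@@]14C[C@@H]5OC(C)(C)O[C@@H]5C4
F5 | step 17 | ring A-closed 3β-alcohol | CC(C)(C)[Si](C)(C)OCC[C@H]1[C@@]23C=C[C@H](O)[C@@](C)(C(=O)O2)[C@H]3[C@H](C(=O)OCC[Si](C)(C)C)[C@@]14C[C@@H]5OC(C)(C)O[C@@H]5C4
F6 | step 7 | cis-3,4-(isopropylidenedioxy)cyclopentane-1-carboxylic acid | OC(=O)[C@H]1C[C@@H]2OC(C)(C)O[C@@H]2C1
F7 | step 7 | (E)-5-[(tert-butyldimethylsilyl)oxy]pent-2-en-1-yl ester of F6 | CC(C)(C)[Si](C)(C)OCC/C=C/COC(=O)[C@H]1C[C@@H]2OC(C)(C)O[C@@H]2C1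
F8 | step 7 | 1-[(3S)-5-(tert-butyldimethylsilyloxy)pent-1-en-3-yl]-cis-3,4-(isopropylidenedioxy)cyclopentane-1-carboxylic acid | C=C[C@H](CCO[Si](C)(C)C(C)(C)C)[C@@]1(C(=O)O)C[C@@H]2OC(C)(C)O[C@@H]2C1
F9 | step 7 | 1-[(3R)-5-(tert-butyldimethylsilyloxy)pent-1-en-3-yl]-cis-3,4-(isopropylidenedioxy)cyclopentane-1-carboxylic acid (mirror image of F8, set aside) | C=C[C@@H](CCO[Si](C)(C)C(C)(C)C)[C@@]1(C(=O)O)C[C@@H]2OC(C)(C)O[C@@H]2C1
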